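The route disconnects the two bonds at C-8, the methine that carries the ring B ether oxygen (O-4′), the C-7 carbinol on ring D and the C-9 hydroxymethyl: O-4′–C-8 and C-7–C-8. Because C-8 lies between a phenol oxygen, an aldehyde-derived carbinol and a carboxyl-derived CH2OH, a phenol, a diazoacetate and an aldehyde can be joined at it in one carbenoid O–H ylide/aldol event that also fixes both stereocentres (7S,8R, erythro). The precursors are 4-bromo-2,6-dimethoxyphenol, ethyl diazoacetate and 4-formylphenyl pivalate. The bromide later becomes a boronate that arylates C-2 of 5,7-bis(benzyloxy)chromone, attaching rings C and A to ring B.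

Key step: step 2

Assumption: the (R)-configured phosphoric acid is taken to deliver the (2S,3S) adduct; should the antipode form, the (S)-acid is used with no other change.

Step 1
Reactants: 1 4-hydroxybenzaldehyde
Product: 2 4-formylphenyl pivalate (4-formylphenyl 2,2-dimethylpropanoate)
Conditions: PivCl, Et3N, DMAP (cat.), CH2Cl2, 0 °C to rt
Reagents that add atoms: pivaloyl chloride, CC(C)(C)C(=O)Cl
Why: Base-mediated O-acylation of the phenol with an acid chloride (esterification) is fast and leaves the aldehyde untouched.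

Step 2
Reactants: 3 4-bromo-2,6-dimethoxyphenol; 4 ethyl diazoacetate; 2 4-formylphenyl pivalate
Product: 6 ethyl (2S,3S)-2-(4-bromo-2,6-dimethoxyphenoxy)-3-hydroxy-3-[4-(pivaloyloxy)phenyl]propanoate (erythro/anti), via oxonium ylide enol 5 (not isolated)
Conditions: Rh2(OAc)4 (1 mol%), (R)-3,3′-bis(2,4,6-triisopropylphenyl)-1,1′-binaphthyl-2,2′-diyl hydrogen phosphate (10 mol%), 4 Å MS, CH2Cl2, −20 °C, 2 in excess, 4 added slowly by syringe pump
Reagents that add atoms: none
Why: Proposed new method: the rhodium carbenoid generated from 4 is attacked by the phenol oxygen of 3 to give an oxonium ylide in equilibrium with enol 5, and the phosphoric acid is expected to hold the enol hydroxyl on its P=O oxygen and the formyl oxygen of 2 on its acidic OH, so that C-8–C-7 bond formation is faster than the 1,2-proton shift that would end in plain O–H insertion. The closest known reaction type is the three-component aldol-type trapping of alcohol-derived oxonium ylides of aryldiazoacetates by activated aldehydes under Rh2(OAc)4 with an acid co-catalyst; a phenol, an acceptor-only diazoacetate and phosphoric acid control of an aldehyde trap have not been combined. No ring is closed. Both new stereocentres arise in the C–C bond-forming transition state: the anti (erythro) relation should come from the hydrogen-bonded cyclic array in which the ring D aryl group turns away from the bulky aryloxy group, and the absolute configuration from the 3,3′-aryl groups of the (R)-acid, which shield one face of the bound aldehyde. The step needs O–H attack instead of ring attack by the carbenoid, which the substitution of 3 secures (OMe at both ortho positions, Br at the para position), and aldol trapping instead of proton shift, which the electron-withdrawing pivalate on 2, its excess and the slow addition of 4 at low temperature favour.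

Step 3
Reactants: 6 ethyl (2S,3S)-2-(4-bromo-2,6-dimethoxyphenoxy)-3-hydroxy-3-[4-(pivaloyloxy)phenyl]propanoate
Product: 7 (1S,2R)-2-(4-bromo-2,6-dimethoxyphenoxy)-1-(4-hydroxyphenyl)propane-1,3-diol
Conditions: LiAlH4, THF, 0 °C; aq. potassium sodium tartrate work-up
Reagents that add atoms: none
Why: Hydride reduction converts the ethyl ester into the C-9 primary alcohol and cleaves the aryl pivalate in the same operation, as is routine for β-hydroxy-α-aryloxy esters, and since no bond to C-7 or C-8 is broken both centres are retained (the C-8 descriptor changes from S to R only because CH2OH ranks below C-7).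

Step 4
Reactants: 7 (1S,2R)-2-(4-bromo-2,6-dimethoxyphenoxy)-1-(4-hydroxyphenyl)propane-1,3-diol
Product: 8 tris-TBS ether of 7: tert-butyl{4-[(1S,2R)-2-(4-bromo-2,6-dimethoxyphenoxy)-1,3-bis(tert-butyldimethylsilyloxy)propyl]phenoxy}dimethylsilane
Conditions: TBSOTf, 2,6-lutidine, CH2Cl2, −78 to 0 °C
Reagents that add atoms: tert-butyldimethylsilyl trifluoromethanesulfonate, CC(C)(C)[Si](C)(C)OS(=O)(=O)C(F)(F)F
Why: Silyl ether formation with a silyl triflate and a hindered pyridine base covers the phenol, the primary hydroxyl and the hindered benzylic hydroxyl at once, which blocks alcohol oxidation and quinone methide chemistry in the later palladium steps.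

Step 5
Reactants: 8 tris-TBS aryl bromide
Product: 9 pinacol boronate: 2-{4-[(1S,2R)-1,3-bis(tert-butyldimethylsilyloxy)-1-(4-tert-butyldimethylsilyloxyphenyl)propan-2-yl]oxy-3,5-dimethoxyphenyl}-4,4,5,5-tetramethyl-1,3,2-dioxaborolane
Conditions: B2pin2, Pd(dppf)Cl2 (5 mol%), KOAc, 1,4-dioxane, 90 °C
Reagents that add atoms: bis(pinacolato)diboron, CC1(C)OB(OC1(C)C)B1OC(C)(C)C(C)(C)O1
Why: Miyaura borylation (oxidative addition of the aryl bromide to zerovalent palladium, acetate-assisted transmetalation with the diboron reagent, reductive elimination) tolerates silyl ethers and does not touch the stereocentres.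

Step 6
Reactants: 10 2′,4′,6′-trihydroxyacetophenone
Product: 11 1-[2,4-bis(benzyloxy)-6-hydroxyphenyl]ethan-1-one
Conditions: BnBr (2.1 equiv), K2CO3, acetone, reflux
Reagents that add atoms: benzyl bromide, BrCc1ccccc1
Why: Williamson etherification under weak base alkylates the two more acidic, non-chelated hydroxyls, while the hydroxyl hydrogen-bonded to the acetyl carbonyl stays free.

Step 7
Reactants: 11 1-[2,4-bis(benzyloxy)-6-hydroxyphenyl]ethan-1-one
Product: 13 5,7-bis(benzyloxy)-4H-chromen-4-one, via enaminone 12 (not isolated)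
Conditions: DMF dimethyl acetal, toluene, 95 °C; then aq. HCl, CH2Cl2, rt
Reagents that add atoms: N,N-dimethylformamide dimethyl acetal, COC(OC)N(C)C
Why: Condensation of the acetyl methyl group with the amide acetal gives enaminone 12, and acid then triggers intramolecular conjugate addition of the phenol with loss of dimethylamine (enaminone route to chromones, a 6-endo addition–elimination).

Step 8
Reactants: 9 pinacol boronate; 13 5,7-bis(benzyloxy)-4H-chromen-4-one
Product: 14 5,7-bis(benzyloxy)-2-{4-[(1S,2R)-1,3-bis(tert-butyldimethylsilyloxy)-1-(4-tert-butyldimethylsilyloxyphenyl)propan-2-yl]oxy-3,5-dimethoxyphenyl}-4H-chromen-4-one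
Conditions: Pd(OAc)2 (10 mol%), 1,10-phenanthroline, O2 (1 atm), DMF, 80 °C
Reagents that add atoms: none
Why: Oxidative (boron) Heck arylation, an established flavone synthesis from chromones and arylboron reagents: aryl transfer from boron to divalent palladium, carbopalladation of the chromone C2=C3 bond with the aryl group going to the electrophilic C-2, and β-hydride elimination after epimerisation through the palladium enolate give the flavone, while O2 returns zerovalent palladium to the divalent state.

Step 9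
Reactants: 14 protected flavone
Product: 15 5,7-bis(benzyloxy)-2-{4-[(1S,2R)-1,3-dihydroxy-1-(4-hydroxyphenyl)propan-2-yl]oxy-3,5-dimethoxyphenyl}-4H-chromen-4-one
Conditions: TBAF, AcOH, THF, 0 °C to rt
Reagents that add atoms: none
Why: Fluoride-mediated desilylation, driven by Si–F bond formation, removes all three silyl groups, and the acetic acid buffer keeps the freed phenol protonated so that the para-hydroxybenzylic C-7 carbinol is neither ionised nor epimerised.

Step 10
Reactants: 15 5,7-di-O-benzyl flavonolignan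
Product: 16 5,7-dihydroxy-2-{4-[(1S,2R)-1,3-dihydroxy-1-(4-hydroxyphenyl)propan-2-yl]oxy-3,5-dimethoxyphenyl}-4H-chromen-4-one (target)
Conditions: H2 (1 atm), Pd/C, EtOAc–THF, rt, stopped at consumption of 15
Reagents that add atoms: none
Why: Catalytic hydrogenolysis cleaves the two aryl benzyl ethers much faster than the benzylic C-7–OH bond or the flavone C2=C3 bond under neutral conditions at 1 atm, as is usual for benzyl-protected arylglycerol β-aryl ethers and flavones.

Compound list
1 | 4-hydroxybenzaldehyde | O=Cc1ccc(O)cc1 | starting material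
2 | 4-formylphenyl pivalate | O=Cc1ccc(OC(=O)C(C)(C)C)cc1 | intermediate
3 | 4-bromo-2,6-dimethoxyphenol | COc1cc(Br)cc(OC)c1O | starting material
4 | ethyl diazoacetate | [N-]=[N+]=CC(=O)OCC | starting material
5 | 2-(4-bromo-2,6-dimethoxyphenoxy)-1-ethoxyethen-1-ol, enol form of the oxonium ylide (alkene geometry not defined) | CCOC(O)=COc1c(OC)cc(Br)cc1OC | intermediate
6 | ethyl (2S,3S)-2-(4-bromo-2,6-dimethoxyphenoxy)-3-hydroxy-3-[4-(pivaloyloxy)phenyl]propanoate | COc1cc(Br)cc(OC)c1O[C@H](C(=O)OCC)[C@@H](O)c1ccc(OC(=O)C(C)(C)C)cc1 | intermediate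
7 | (1S,2R)-2-(4-bromo-2,6-dimethoxyphenoxy)-1-(4-hydroxyphenyl)propane-1,3-diol | COc1cc(Br)cc(OC)c1O[C@H](CO)[C@@H](O)c1ccc(O)cc1 | intermediate
8 | tert-butyl{4-[(1S,2R)-2-(4-bromo-2,6-dimethoxyphenoxy)-1,3-bis(tert-butyldimethylsilyloxy)propyl]phenoxy}dimethylsilane | COc1cc(Br)cc(OC)c1O[C@H](CO[Si](C)(C)C(C)(C)C)[C@@H](O[Si](C)(C)C(C)(C)C)c1ccc(O[Si](C)(C)C(C)(C)C)cc1 | intermediate
9 | 2-{4-[(1S,2R)-1,3-bis(tert-butyldimethylsilyloxy)-1-(4-tert-butyldimethylsilyloxyphenyl)propan-2-yl]oxy-3,5-dimethoxyphenyl}-4,4,5,5-tetramethyl-1,3,2-dioxaborolane | COc1cc(B2OC(C)(C)C(C)(C)O2)cc(OC)c1O[C@H](CO[Si](C)(C)C(C)(C)C)[C@@H](O[Si](C)(C)C(C)(C)C)c1ccc(O[Si](C)(C)C(C)(C)C)cc1 | intermediate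
10 | 2′,4′,6′-trihydroxyacetophenone | CC(=O)c1c(O)cc(O)cc1O | starting material
11 | 1-[2,4-bis(benzyloxy)-6-hydroxyphenyl]ethan-1-one | CC(=O)c1c(O)cc(OCc2ccccc2)cc1OCc1ccccc1 | intermediate
12 | (E)-1-[2,4-bis(benzyloxy)-6-hydroxyphenyl]-3-(dimethylamino)prop-2-en-1-one | CN(C)/C=C/C(=O)c1c(O)cc(OCc2ccccc2)cc1OCc1ccccc1 | intermediate
13 | 5,7-bis(benzyloxy)-4H-chromen-4-one | O=c1ccoc2cc(OCc3ccccc3)cc(OCc3ccccc3)c12 | intermediate
14 | 5,7-bis(benzyloxy)-2-{4-[(1S,2R)-1,3-bis(tert-butyldimethylsilyloxy)-1-(4-tert-butyldimethylsilyloxyphenyl)propan-2-yl]oxy-3,5-dimethoxyphenyl}-4H-chromen-4-one | COc1cc(-c2cc(=O)c3c(OCc4ccccc4)cc(OCc4ccccc4)cc3o2)cc(OC)c1O[C@H](CO[Si](C)(C)C(C)(C)C)[C@@H](O[Si](C)(C)C(C)(C)C)c1ccc(O[Si](C)(C)C(C)(C)C)cc1 | intermediate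
15 | 5,7-bis(benzyloxy)-2-{4-[(1S,2R)-1,3-dihydroxy-1-(4-hydroxyphenyl)propan-2-yl]oxy-3,5-dimethoxyphenyl}-4H-chromen-4-one | COc1cc(-c2cc(=O)c3c(OCc4ccccc4)cc(OCc4ccccc4)cc3o2)cc(OC)c1O[C@H](CO)[C@@H](O)c1ccc(O)cc1 | intermediate
16 | 5,7-dihydroxy-2-{4-[(1S,2R)-1,3-dihydroxy-1-(4-hydroxyphenyl)propan-2-yl]oxy-3,5-dimethoxyphenyl}-4H-chromen-4-one | COc1cc(-c2cc(=O)c3c(O)cc(O)cc3o2)cc(OC)c1O[C@H](CO)[C@@H](O)c1ccc(O)cc1 | target

Total step count: 10 (steps 1–5 and 8–10 on the main line, steps 6–7 for the chromone partner).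
Longest linear sequence: 8 steps (1, 2, 3, 4, 5, 8, 9, 10).

Steps most likely to fail

Step 2 (proposed new method). The proton shift within the ylide may outrun C–C bond formation, so that only O–H insertion occurs, or the diastereofacial and enantiofacial control may be insufficient. The fallback makes the same C-7–C-8 bond by auxiliary-controlled aldol chemistry; it sets out from 3 and comes back to the route at 7. O-Alkylation of 3 with commercial (S)-4-benzyl-3-(chloroacetyl)oxazolidin-2-one (K2CO3, NaI, acetone) should give the aryloxyacetyl imide (4S)-4-benzyl-3-[(4-bromo-2,6-dimethoxyphenoxy)acetyl]oxazolidin-2-one F1. Its dibutylboron enolate (Bu2BOTf, iPr2NEt, CH2Cl2, −78 °C) should add to aldehyde 2 in a syn-selective Evans aldol reaction to give (4S)-4-benzyl-3-[(2S,3R)-2-(4-bromo-2,6-dimethoxyphenoxy)-3-hydroxy-3-(4-pivaloyloxyphenyl)propanoyl]oxazolidin-2-one F2, which already has the required C-8 configuration. Mitsunobu inversion of the benzylic carbinol (4-nitrobenzoic acid, PPh3, DIAD, THF) should then give the erythro ester (1S,2S)-3-[(4S)-4-benzyl-2-oxooxazolidin-3-yl]-2-(4-bromo-2,6-dimethoxyphenoxy)-3-oxo-1-[4-(pivaloyloxy)phenyl]propyl 4-nitrobenzoate F3. Excess LiBH4 in THF–MeOH should detach the auxiliary reductively and cleave the nitrobenzoate and the pivalate, giving triol 7.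

Step 8. Protodeboronation or homocoupling of the electron-rich boronate may outpace carbopalladation, or palladium turnover under O2 may stall. The fallback separates C–C bond formation from oxidation; it sets out from 9 and 13 and comes back at 14. Rhodium-catalysed 1,4-addition of 9 to 13 ([Rh(cod)OH]2, dioxane–H2O, 60 °C) should give the flavanone 5,7-bis(benzyloxy)-2-{4-[(1S,2R)-1,3-bis(tert-butyldimethylsilyloxy)-1-(4-tert-butyldimethylsilyloxyphenyl)propan-2-yl]oxy-3,5-dimethoxyphenyl}chroman-4-one F4 as a mixture of C-2 epimers, which does not matter. Aerobic dehydrogenation (Pd(TFA)2, DMSO, O2, 80 °C) should then give flavone 14.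

Step 10. Over-reduction may occur, either by hydrogenolysis of the benzylic C-7–O bond of the free para-hydroxybenzyl alcohol or by saturation of C2=C3. The fallback reverses the order of deprotection, so that C-7 still carries its silyl ether during hydrogenolysis; it sets out from 14 and comes back at 16. Hydrogenolysis of 14 (H2, Pd/C, EtOAc) should give 2-{4-[(1S,2R)-1,3-bis(tert-butyldimethylsilyloxy)-1-(4-tert-butyldimethylsilyloxyphenyl)propan-2-yl]oxy-3,5-dimethoxyphenyl}-5,7-dihydroxy-4H-chromen-4-one F5, and buffered fluoride (TBAF, AcOH, THF) should then release target 16.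

Further compounds
F1 | step 2 | (4S)-4-benzyl-3-[(4-bromo-2,6-dimethoxyphenoxy)acetyl]oxazolidin-2-one | COc1cc(Br)cc(OC)c1OCC(=O)N1[C@@H](Cc2ccccc2)COC1=O
F2 | step 2 | (4S)-4-benzyl-3-[(2S,3R)-2-(4-bromo-2,6-dimethoxyphenoxy)-3-hydroxy-3-(4-pivaloyloxyphenyl)propanoyl]oxazolidin-2-one | COc1cc(Br)cc(OC)c1O[C@H](C(=O)N1[C@@H](Cc2ccccc2)COC1=O)[C@H](O)c1ccc(OC(=O)C(C)(C)C)cc1
F3 | step 2 | (1S,2S)-3-[(4S)-4-benzyl-2-oxooxazolidin-3-yl]-2-(4-bromo-2,6-dimethoxyphenoxy)-3-oxo-1-[4-(pivaloyloxy)phenyl]propyl 4-nitrobenzoate | COc1cc(Br)cc(OC)c1O[C@H](C(=O)N1[C@@H](Cc2ccccc2)COC1=O)[C@@H](OC(=O)c1ccc(cc1)[N+](=O)[O-])c1ccc(OC(=O)C(C)(C)C)cc1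
F4 | step 8 | 5,7-bis(benzyloxy)-2-{4-[(1S,2R)-1,3-bis(tert-butyldimethylsilyloxy)-1-(4-tert-butyldimethylsilyloxyphenyl)propan-2-yl]oxy-3,5-dimethoxyphenyl}chroman-4-one (C-2 epimers) | COc1cc(C2CC(=O)c3c(OCc4ccccc4)cc(OCc4ccccc4)cc3O2)cc(OC)c1O[C@H](CO[Si](C)(C)C(C)(C)C)[C@@H](O[Si](C)(C)C(C)(C)C)c1ccc(O[Si](C)(C)C(C)(C)C)cc1
F5 | step 10 | 2-{4-[(1S,2R)-1,3-bis(tert-butyldimethylsilyloxy)-1-(4-tert-butyldimethylsilyloxyphenyl)propan-2-yl]oxy-3,5-dimethoxyphenyl}-5,7-dihydroxy-4H-chromen-4-one | COc1cc(-c2cc(=O)c3c(O)cc(O)cc3o2)cc(OC)c1O[C@H](CO[Si](C)(C)C(C)(C)C)[C@@H](O[Si](C)(C)C(C)(C)C)c1ccc(O[Si](C)(C)C(C)(C)C)cc1
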